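**Retrosynthetic overview**
1. Last disconnection: a double retro-aromatic-Claisen. The A-ring pyran and the B-ring C-prenyl group are both traced back to O-bound C5 units on one simple chalcone (a 1,1-dimethylpropargyl ether on O-4′, a 1,1-dimethylallyl ether on O-4).
2. That chalcone bis-ether ⇒ (enone C=C) a 2-hydroxy-4-alkoxyacetophenone + a 4-alkoxybenzaldehyde; the two ethers are the only phenol protection needed.
3. Aryl–O disconnections: the propargyl ether from 2,4-dihydroxyacetophenone (O-alkylation); the reverse-prenyl ether from 4-fluorobenzaldehyde (SNAr).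
4. Ring order: both benzene rings are purchased. The only ring built is the 2H-pyran, closed in the final step, in the same operation that C-prenylates ring B.

Assumption: the target has no stereocentre (it is achiral), so "single enantiomer" is read as the single (E)-enone isomer drawn.

**Step 1**
Reactants: 1, 2,4-dihydroxyacetophenone; 2, 3-chloro-3-methylbut-1-yne
Product: 3, 1-[2-hydroxy-4-(2-methylbut-3-yn-2-yloxy)phenyl]ethan-1-one
Conditions: K2CO3, KI, CuI (cat.), acetone, reflux
Reagents that add atoms: 3-chloro-3-methylbut-1-yne, C#CC(C)(C)Cl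
Why: Copper-assisted propargylic O-alkylation of a phenol; the 2-OH is hydrogen-bonded to the ketone, so only the 4-OH reacts.

**Step 2**
Reactants: 4, 4-fluorobenzaldehyde; 5, 2-methylbut-3-en-2-ol
Product: 6, 4-(2-methylbut-3-en-2-yloxy)benzaldehyde
Conditions: 5, KHMDS, THF, 0 °C (pre-form alkoxide); then 4, THF–DMF, 0 → 25 °C
Reagents that add atoms: 2-methylbut-3-en-2-ol, C=CC(C)(C)O
Why: SNAr of the para-formyl-activated C–F bond by a tertiary alkoxide (analogous to 4-fluorobenzaldehyde + KOtBu giving 4-tert-butoxybenzaldehyde); the temperature is kept at or below 25 °C so the ether does not rearrange early.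

**Step 3**
Reactants: 3, propargyl ether ketone; 6, reverse-prenyl ether aldehyde
Product: 7, (E)-1-[2-hydroxy-4-(2-methylbut-3-yn-2-yloxy)phenyl]-3-[4-(2-methylbut-3-en-2-yloxy)phenyl]prop-2-en-1-one
Conditions: 50% aq. KOH, EtOH, 0 °C → rt, 24 h; cold aq. NH4Cl quench to pH ~6 (no strong acid)
Reagents that add atoms: none (all heavy atoms come from 3 and 6)
Why: Claisen–Schmidt aldol condensation with E1cB dehydration gives the thermodynamic E-enone; both tertiary ethers are base-stable and mask the two reactive phenols, so only the chelated 2′-OH is free.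

**Step 4**
Reactants: 7, chalcone bis-ether
Product: 8, paratocarpin B
Conditions: o-xylene (0.02 M, degassed), BHT (5 mol %), sealed tube, 110 °C 2 h, then 140 °C 14 h
Reagents that add atoms: none (isomerisation, C25H26O4 → C25H26O4)
Why: Proposed new method: a one-pot double dearomative Claisen cascade in which ring B undergoes a [3,3] shift of the 1,1-dimethylallyl ether to a 6-prenylcyclohexa-2,4-dienone that re-aromatises to the o-prenylphenol (both ortho positions are equivalent), while ring A undergoes a [3,3] shift of the 1,1-dimethylpropargyl ether to C-3′ (the 2′-OH···O=C chelate fixes C3′=C4′ double-bond character, favouring the angular isomer) to give an allenyl dienone that enolises, undergoes a 1,5-H shift to an o-quinone methide and closes by oxa-6π electrocyclisation to the 2,2-dimethyl-2H-chromene; the closest known reactions are the separate thermal Claisen rearrangements of aryl 1,1-dimethylpropargyl ethers (to 2,2-dimethylchromenes) and of aryl 1,1-dimethylallyl ethers (to o-prenylphenols); no stereocentre is formed and the E-enone is the thermodynamic geometry.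

**Compound list**
1 | 2,4-dihydroxyacetophenone | CC(=O)c1ccc(O)cc1O | starting material
2 | 3-chloro-3-methylbut-1-yne | C#CC(C)(C)Cl | starting material
3 | 1-[2-hydroxy-4-(2-methylbut-3-yn-2-yloxy)phenyl]ethan-1-one | CC(=O)c1ccc(OC(C)(C)C#C)cc1O | intermediate
4 | 4-fluorobenzaldehyde | O=Cc1ccc(F)cc1 | starting material
5 | 2-methylbut-3-en-2-ol | C=CC(C)(C)O | starting material
6 | 4-(2-methylbut-3-en-2-yloxy)benzaldehyde | C=CC(C)(C)Oc1ccc(C=O)cc1 | intermediate
7 | (E)-1-[2-hydroxy-4-(2-methylbut-3-yn-2-yloxy)phenyl]-3-[4-(2-methylbut-3-en-2-yloxy)phenyl]prop-2-en-1-one | C#CC(C)(C)Oc1ccc(C(=O)/C=C/c2ccc(OC(C)(C)C=C)cc2)c(O)c1 | intermediate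
8 | paratocarpin B, (E)-1-(5-hydroxy-2,2-dimethyl-2H-chromen-6-yl)-3-[4-hydroxy-3-(3-methylbut-2-en-1-yl)phenyl]prop-2-en-1-one | CC(C)=CCc1cc(/C=C/C(=O)c2ccc3c(c2O)C=CC(C)(C)O3)ccc1O | target

**Totals**
Total steps: 4. Longest linear sequence: 3 (step 1 or 2 → step 3 → step 4).

**Three steps most likely to fail, with fallbacks**
1. Step 4 (double Claisen cascade). Risks are the linear chromene regioisomer, thermal closure of the 2′-hydroxychalcone to a flavanone, and loss of isoprene from the B-ring ether. Fallback: decouple the rearrangements from the chalcone. Heat 3 alone to 1-(5-hydroxy-2,2-dimethyl-2H-chromen-6-yl)ethanone and 6 alone to 4-hydroxy-3-prenylbenzaldehyde, MOM-protect the aldehyde's phenol, then do the aldol condensation and deprotect.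
2. Step 2 (SNAr with a hindered tertiary alkoxide). Risks are competing carbonyl addition with Tishchenko-type hydride transfer, and E2 loss of isoprene from the product. Fallback: build the ether from the phenol side. O-alkylate 4-hydroxybenzaldehyde with 2 (DBU, cat. CuCl2, MeCN), then semi-hydrogenate the alkyne (Lindlar catalyst, quinoline, H2) to reach 6.
3. Step 3 (Claisen–Schmidt). Risks are stalling, or base-promoted flavanone formation from the 2′-hydroxychalcone. Fallback: a stepwise directed aldol. Form the dianion of 3 (LiHMDS, 2.2 equiv, THF, −78 °C), add 6 to give the β-hydroxy ketone, then eliminate separately (MsCl, Et3N, then DBU) to the E-enone.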